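**Plan**
- Retrosynthesis first removes the C4 methyl ether, then cuts the ring bond C3–C4. In the ring C1 (C=O), C2=C3, C4 (OMe), C5, C6 (quaternary), C3 is an alkene carbon bonded to a carbinol carbon that lies 1,3 to C6, which is the retron of an alkenyl-metal addition to an aldehyde.
- The open chain is then cut at C1–C2 (alkynide plus lactone carbonyl), at both C6–CH2 bonds (lactone enolate alkylations) and at C7–C8 (crotylation of the aryl aldehyde).
- Forward: crotylation joins C7–C8, hydroboration and oxidative lactonisation give a γ-lactone (O, C8, C7, C6, C1), two alkylations load C6, an alkynide opens the lactone, and the (Z)-iodo enone and the aldehyde are unveiled. The cyclohexenone, the only carbocycle formed, closes in the penultimate step and O-methylation ends the route.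
- Stereochemistry: C7 and C8 come from a catalyst-controlled syn crotylation. C6 comes from the second alkylation, anti to the cis methyl and aryl groups of the lactone. C4 comes from the C6-controlled half-chair ring closure.

Key step: step 11

Assumption: megaphone numbering is used throughout (ring C1–C6 as above, side chain C7 bearing methyl and C8 bearing acetoxy and aryl), and the (R) antipode of the phosphoric acid catalyst is taken to open the Re face of the aldehyde; if the sense is the opposite, its mirror image is used.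

Step 1
Reactants: 1 3,4,5-trimethoxybenzaldehyde; 2 (Z)-crotylboronic acid pinacol ester
Product: 3 (1R,2S)-2-methyl-1-(3,4,5-trimethoxyphenyl)but-3-en-1-ol
Conditions: (R)-TRIP (5 mol %), 4 Å MS, toluene, −30 °C; aq. NaHCO3 work-up
Reagents that add atoms: none
Why: Chiral phosphoric acid-catalysed crotylboration through a closed chair transition state, in which the (Z)-crotyl geometry should give the syn C7-methyl/C8-hydroxyl relation and the catalyst should direct attack to the Re face of the aldehyde (8R, hence 7S).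

Step 2
Reactants: 3 (1R,2S)-2-methyl-1-(3,4,5-trimethoxyphenyl)but-3-en-1-ol
Product: 5 (1R,2S)-2-methyl-1-(3,4,5-trimethoxyphenyl)butane-1,4-diol, via B-alkyl-9-BBN adduct 4 (not isolated)
Conditions: 9-BBN (2.2 equiv), THF, 0 °C → rt; then NaOH, H2O2, 0 °C
Reagents that add atoms: 9-borabicyclo[3.3.1]nonane, B1C2CCCC1CCC2 (carried in 4 only); hydrogen peroxide, OO
Why: Anti-Markovnikov hydroboration–oxidation of the terminal alkene installs the future C1 oxygen without touching C7 or C8.

Step 3
Reactants: 5 (1R,2S)-2-methyl-1-(3,4,5-trimethoxyphenyl)butane-1,4-diol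
Product: 7 (4S,5R)-4-methyl-5-(3,4,5-trimethoxyphenyl)oxolan-2-one, via lactol 6 (not isolated)
Conditions: TEMPO (cat.), PhI(OAc)2 (2.5 equiv), CH2Cl2, rt
Reagents that add atoms: none
Why: Oxidative lactonisation of a 1,4-diol, in which the primary alcohol is oxidised selectively, the aldehyde closes onto the C8 hydroxyl as the lactol and this is oxidised again, giving the cis-β-methyl-γ-aryl lactone with both stereocentres untouched.

Step 4
Reactants: 7 (4S,5R)-4-methyl-5-(3,4,5-trimethoxyphenyl)oxolan-2-one; 8 allyl bromide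
Product: 9 (3S,4S,5R)-4-methyl-3-(prop-2-en-1-yl)-5-(3,4,5-trimethoxyphenyl)oxolan-2-one
Conditions: LiN(i-Pr)2, THF, −78 °C; then 8, −78 → −40 °C
Reagents that add atoms: none
Why: Lactone enolate alkylation with a reactive allylic bromide, expected to place the allyl group trans to the C7 methyl group, although the C6 configuration here is of no consequence because this centre is enolised again in step 6.

Step 5
Reactants: 9 (3S,4S,5R)-4-methyl-3-(prop-2-en-1-yl)-5-(3,4,5-trimethoxyphenyl)oxolan-2-one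
Product: 11 (3S,4S,5R)-3-(2,2-dimethoxyethyl)-4-methyl-5-(3,4,5-trimethoxyphenyl)oxolan-2-one, via aldehyde 10 (not isolated)
Conditions: O3, CH2Cl2/MeOH, −78 °C (stopped at first excess); Me2S; then HC(OMe)3, TsOH·H2O (cat.), rt
Reagents that add atoms: ozone, [O-][O+]=O (oxygen of 10 only); trimethyl orthoformate, COC(OC)OC; methanol, CO
Why: Ozonolysis of the terminal alkene, which reacts far faster than the arene, followed by acid-catalysed acetalisation, stores the C5–C4 arm as a base-stable dimethyl acetal at the aldehyde oxidation level.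

Step 6
Reactants: 11 (3S,4S,5R)-3-(2,2-dimethoxyethyl)-4-methyl-5-(3,4,5-trimethoxyphenyl)oxolan-2-one; 8 allyl bromide
Product: 12 (3R,4S,5R)-3-(2,2-dimethoxyethyl)-4-methyl-3-(prop-2-en-1-yl)-5-(3,4,5-trimethoxyphenyl)oxolan-2-one
Conditions: LiN(i-Pr)2, THF, −78 °C; then 8, DMPU, −78 → −20 °C
Reagents that add atoms: none
Why: Second lactone enolate alkylation, in which the planar, fully substituted enolate should be attacked on the face opposite the cis C7 methyl and C8 aryl groups, so that allyl ends trans and the acetal arm cis to the methyl group, which is the 6R quaternary centre (1,2-induction in a γ-butyrolactone enolate).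

Step 7
Reactants: 12 (3R,4S,5R)-3-(2,2-dimethoxyethyl)-4-methyl-3-(prop-2-en-1-yl)-5-(3,4,5-trimethoxyphenyl)oxolan-2-one; 13 ethynyltrimethylsilane
Product: 14 (4R,5S,6R)-4-(2,2-dimethoxyethyl)-6-hydroxy-5-methyl-4-(prop-2-en-1-yl)-6-(3,4,5-trimethoxyphenyl)-1-(trimethylsilyl)hex-1-yn-3-one
Conditions: 13, n-BuLi, THF, −78 °C; then 12, −78 → −40 °C; AcOH, −78 °C
Reagents that add atoms: none
Why: Addition of a lithium alkynide to a lactone that has no α-hydrogen (C6 is quaternary), where the lithium lactolate is stable in the cold and is protonated before it can release the ketone, so a second addition is avoided and the hydroxy ynone (in equilibrium with its five-membered hemiketal) should result.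

Step 8
Reactants: 14 (4R,5S,6R)-4-(2,2-dimethoxyethyl)-6-hydroxy-5-methyl-4-(prop-2-en-1-yl)-6-(3,4,5-trimethoxyphenyl)-1-(trimethylsilyl)hex-1-yn-3-one
Product: 15 (1R,2S,3R)-3-(2,2-dimethoxyethyl)-2-methyl-4-oxo-3-(prop-2-en-1-yl)-1-(3,4,5-trimethoxyphenyl)-6-(trimethylsilyl)hex-5-yn-1-yl acetate
Conditions: Ac2O, Et3N, DMAP (cat.), CH2Cl2, 0 °C → rt
Reagents that add atoms: acetic anhydride, CC(=O)OC(C)=O
Why: DMAP-catalysed acylation of the secondary benzylic alcohol, in which the tertiary hemiketal hydroxyl of the ring tautomer is far more hindered, so the ring–chain equilibrium should drain through the open form to the C8 acetate while the silyl cap keeps the ynone inert to the amines.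

Step 9
Reactants: 15 (1R,2S,3R)-3-(2,2-dimethoxyethyl)-2-methyl-4-oxo-3-(prop-2-en-1-yl)-1-(3,4,5-trimethoxyphenyl)-6-(trimethylsilyl)hex-5-yn-1-yl acetate
Product: 17 (1R,2S,3R,5Z)-3-(2,2-dimethoxyethyl)-6-iodo-2-methyl-4-oxo-3-(prop-2-en-1-yl)-1-(3,4,5-trimethoxyphenyl)hex-5-en-1-yl acetate, via terminal ynone 16 (not isolated)
Conditions: Bu4NF, AcOH, THF, −20 °C; then NaI (3 equiv), AcOH, rt
Reagents that add atoms: sodium iodide, [Na+].[I-]
Why: Acetic acid-buffered fluoride removes the alkynyl silyl group without harming acetate or acetal, and the labile terminal ynone is hydroiodinated in the same flask by conjugate addition of iodide and protonation of the iodoallenol, which gives the kinetic (Z)-β-iodo enone.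

Step 10
Reactants: 17 (1R,2S,3R,5Z)-3-(2,2-dimethoxyethyl)-6-iodo-2-methyl-4-oxo-3-(prop-2-en-1-yl)-1-(3,4,5-trimethoxyphenyl)hex-5-en-1-yl acetate
Product: 18 (1R,2S,3R,5Z)-6-iodo-2-methyl-4-oxo-3-(2-oxoethyl)-3-(prop-2-en-1-yl)-1-(3,4,5-trimethoxyphenyl)hex-5-en-1-yl acetate
Conditions: TsOH·H2O (cat.), acetone/H2O (10:1), rt
Reagents that add atoms: water, O
Why: Mild acid-catalysed acetal hydrolysis (transacetalisation to acetone) in the absence of iodide, so the Z geometry should be kept, and the γ-keto aldehyde can neither form a furan nor enolise toward C6 because C6 is quaternary.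

Step 11
Reactants: 18 (1R,2S,3R,5Z)-6-iodo-2-methyl-4-oxo-3-(2-oxoethyl)-3-(prop-2-en-1-yl)-1-(3,4,5-trimethoxyphenyl)hex-5-en-1-yl acetate
Product: 19 (1R,2S)-2-[(1R,5R)-5-hydroxy-2-oxo-1-(prop-2-en-1-yl)cyclohex-3-en-1-yl]-1-(3,4,5-trimethoxyphenyl)propyl acetate
Conditions: CrCl2 (6 equiv), NiCl2 (2 mol %), degassed DMF, rt, 0.005 M; aq. NH4Cl
Reagents that add atoms: none
Why: Zerovalent nickel, formed from NiCl2 by CrCl2, inserts into the C3–I bond with retention, and transmetalation gives a (Z)-alkenyl species of trivalent chromium that adds to the C4 aldehyde. The closest known reaction type is the intramolecular Nozaki–Hiyama–Kishi coupling of an alkenyl iodide with an aldehyde, for which β-iodo enones are established partners. The new C3–C4 bond closes the cyclohexenone ring (C1–C6) in a 6-exo-trig attack on the aldehyde carbonyl, which the Z geometry places within reach of C3. The new C4 stereocentre is controlled by C6: in the half-chair transition state the branched C7 side chain should sit pseudo-equatorial and the allyl group axial, and the aldehyde oxygen, held near chromium in the plane of the enone, is equatorial, so the C4 oxygen ends cis to the side chain (4R). The step needs chemoselectivity for the aldehyde over the C1 ketone, the acetate and the allyl group, which the aldehyde preference of organochromium reagents and the shielding of C1 by the quaternary C6 should secure.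

Step 12
Reactants: 19 (1R,2S)-2-[(1R,5R)-5-hydroxy-2-oxo-1-(prop-2-en-1-yl)cyclohex-3-en-1-yl]-1-(3,4,5-trimethoxyphenyl)propyl acetate
Product: 20 megaphone acetate, (1R,2S)-2-[(1R,5R)-5-methoxy-2-oxo-1-(prop-2-en-1-yl)cyclohex-3-en-1-yl]-1-(3,4,5-trimethoxyphenyl)propyl acetate
Conditions: Me3OBF4, 1,8-bis(dimethylamino)naphthalene, CH2Cl2, 0 °C → rt
Reagents that add atoms: trimethyloxonium tetrafluoroborate, C[O+](C)C.F[B-](F)(F)F
Why: O-Methylation of the allylic C4 alcohol with Meerwein's salt buffered by a hindered, non-nucleophilic amine, which avoids an alkoxide (no acetate migration, no isomerisation of the γ-hydroxy enone) and leaves the C4–O bond intact, so the 4R configuration is retained.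

**Compound list**
1 | 3,4,5-trimethoxybenzaldehyde | COc1cc(C=O)cc(OC)c1OC | starting material
2 | (Z)-crotylboronic acid pinacol ester, 2-[(2Z)-but-2-en-1-yl]-4,4,5,5-tetramethyl-1,3,2-dioxaborolane | C/C=C\CB1OC(C)(C)C(C)(C)O1 | starting material
3 | (1R,2S)-2-methyl-1-(3,4,5-trimethoxyphenyl)but-3-en-1-ol (syn) | C=C[C@H](C)[C@@H](O)c1cc(OC)c(OC)c(OC)c1 | intermediate
4 | (1R,2S)-4-(9-borabicyclo[3.3.1]nonan-9-yl)-2-methyl-1-(3,4,5-trimethoxyphenyl)butan-1-ol (not isolated) | B1(C2CCCC1CCC2)CC[C@H](C)[C@@H](O)c1cc(OC)c(OC)c(OC)c1 | intermediate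
5 | (1R,2S)-2-methyl-1-(3,4,5-trimethoxyphenyl)butane-1,4-diol | OCC[C@H](C)[C@@H](O)c1cc(OC)c(OC)c(OC)c1 | intermediate
6 | (4S,5R)-4-methyl-5-(3,4,5-trimethoxyphenyl)oxolan-2-ol, either anomer (not isolated) | OC1C[C@H](C)[C@@H](O1)c2cc(OC)c(OC)c(OC)c2 | intermediate
7 | (4S,5R)-4-methyl-5-(3,4,5-trimethoxyphenyl)oxolan-2-one (methyl and aryl cis) | O=C1C[C@H](C)[C@@H](O1)c2cc(OC)c(OC)c(OC)c2 | intermediate
8 | allyl bromide (3-bromoprop-1-ene) | C=CCBr | starting material
9 | (3S,4S,5R)-4-methyl-3-(prop-2-en-1-yl)-5-(3,4,5-trimethoxyphenyl)oxolan-2-one (allyl trans to methyl) | O=C1[C@@H](CC=C)[C@H](C)[C@@H](O1)c2cc(OC)c(OC)c(OC)c2 | intermediate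
10 | 2-[(3S,4S,5R)-4-methyl-2-oxo-5-(3,4,5-trimethoxyphenyl)oxolan-3-yl]acetaldehyde (not isolated) | O=C1[C@@H](CC=O)[C@H](C)[C@@H](O1)c2cc(OC)c(OC)c(OC)c2 | intermediate
11 | (3S,4S,5R)-3-(2,2-dimethoxyethyl)-4-methyl-5-(3,4,5-trimethoxyphenyl)oxolan-2-one | O=C1[C@@H](CC(OC)OC)[C@H](C)[C@@H](O1)c2cc(OC)c(OC)c(OC)c2 | intermediate
12 | (3R,4S,5R)-3-(2,2-dimethoxyethyl)-4-methyl-3-(prop-2-en-1-yl)-5-(3,4,5-trimethoxyphenyl)oxolan-2-one (allyl trans, acetal arm cis to methyl) | O=C1[C@](CC=C)(CC(OC)OC)[C@H](C)[C@@H](O1)c2cc(OC)c(OC)c(OC)c2 | intermediate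
13 | ethynyltrimethylsilane | C#C[Si](C)(C)C | starting material
14 | (4R,5S,6R)-4-(2,2-dimethoxyethyl)-6-hydroxy-5-methyl-4-(prop-2-en-1-yl)-6-(3,4,5-trimethoxyphenyl)-1-(trimethylsilyl)hex-1-yn-3-one | C=CC[C@@](CC(OC)OC)([C@H](C)[C@@H](O)c1cc(OC)c(OC)c(OC)c1)C(=O)C#C[Si](C)(C)C | intermediate
15 | (1R,2S,3R)-3-(2,2-dimethoxyethyl)-2-methyl-4-oxo-3-(prop-2-en-1-yl)-1-(3,4,5-trimethoxyphenyl)-6-(trimethylsilyl)hex-5-yn-1-yl acetate | C=CC[C@@](CC(OC)OC)([C@H](C)[C@@H](OC(C)=O)c1cc(OC)c(OC)c(OC)c1)C(=O)C#C[Si](C)(C)C | intermediate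
16 | (1R,2S,3R)-3-(2,2-dimethoxyethyl)-2-methyl-4-oxo-3-(prop-2-en-1-yl)-1-(3,4,5-trimethoxyphenyl)hex-5-yn-1-yl acetate (not isolated) | C=CC[C@@](CC(OC)OC)([C@H](C)[C@@H](OC(C)=O)c1cc(OC)c(OC)c(OC)c1)C(=O)C#C | intermediate
17 | (1R,2S,3R,5Z)-3-(2,2-dimethoxyethyl)-6-iodo-2-methyl-4-oxo-3-(prop-2-en-1-yl)-1-(3,4,5-trimethoxyphenyl)hex-5-en-1-yl acetate | C=CC[C@@](CC(OC)OC)([C@H](C)[C@@H](OC(C)=O)c1cc(OC)c(OC)c(OC)c1)C(=O)/C=C\I | intermediate
18 | (1R,2S,3R,5Z)-6-iodo-2-methyl-4-oxo-3-(2-oxoethyl)-3-(prop-2-en-1-yl)-1-(3,4,5-trimethoxyphenyl)hex-5-en-1-yl acetate | C=CC[C@@](CC=O)([C@H](C)[C@@H](OC(C)=O)c1cc(OC)c(OC)c(OC)c1)C(=O)/C=C\I | intermediate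
19 | (1R,2S)-2-[(1R,5R)-5-hydroxy-2-oxo-1-(prop-2-en-1-yl)cyclohex-3-en-1-yl]-1-(3,4,5-trimethoxyphenyl)propyl acetate (C4 hydroxyl cis to the C7 side chain) | C=CC[C@]1([C@H](C)[C@@H](OC(C)=O)c2cc(OC)c(OC)c(OC)c2)C[C@@H](O)C=CC1=O | intermediate
20 | megaphone acetate, (1R,2S)-2-[(1R,5R)-5-methoxy-2-oxo-1-(prop-2-en-1-yl)cyclohex-3-en-1-yl]-1-(3,4,5-trimethoxyphenyl)propyl acetate | C=CC[C@]1([C@H](C)[C@@H](OC(C)=O)c2cc(OC)c(OC)c(OC)c2)C[C@@H](OC)C=CC1=O | target

**Step count**
Total: 12 steps. Longest linear sequence: 12 steps, from 1 to 20.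

**Steps most likely to fail**

Step 11. The alkenylchromium may add to both faces of the aldehyde if the half-chair with the side chain axial competes, and the Z iodide may drift toward E before closure. The fallback sets out from 18 and sets C4 by reagent control. The ring closure is run without seeking selectivity, and the carbinol mixture, 19 together with its C4 epimer F1, is oxidised with MnO2 in CH2Cl2 to the ene-1,4-dione F2. Its C4 carbonyl, the less hindered of the two because C1 abuts the quaternary C6, is then reduced by Corey–Bakshi–Shibata reduction with catecholborane in toluene at −78 °C, using the oxazaborolidine antipode that gives the 4R carbinol (expected to be (S)-Me-CBS if the alkenyl arm acts as the large group). The route is rejoined at 19.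

Step 7. The alkynide may fail to add to the neopentyl-type lactone carbonyl, or the lactolate may collapse early and take up a second alkynide; the hemiketal form of 14 may also resist clean acylation in step 8. The fallback sets out from 12 and builds the ynone by aldehyde alkynylation instead of lactone opening. LiAlH4 in THF reduces the lactone to the diol F3. The primary neopentyl hydroxyl is silylated selectively (t-BuMe2SiCl, imidazole) to the silyl ether F4, and the benzylic hydroxyl is acetylated (Ac2O, DMAP) to the acetate F5. HF·pyridine frees the primary alcohol F6, and Dess–Martin periodinane gives the non-enolisable aldehyde F7. LiC≡CSiMe3 at −78 °C should add to the aldehyde in preference to the acetate, giving the propargylic alcohol F8 as either carbinol epimer, and a second Dess–Martin oxidation rejoins the route at 15.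

Step 6. The facial bias of the lactone enolate may be eroded in the quaternising alkylation, leaving a mixture at C6. The fallback sets out from 11 and replaces the lithium enolate by a softer nucleophile and the allyl bromide by a bulky, ligand-bearing electrophile. LiN(i-Pr)2 and Me3SiCl give the silyl ketene acetal F9, which is allylated under Tsuji–Trost conditions (allyl methyl carbonate, Pd2(dba)3 as the source of zerovalent palladium, DACH-phenyl Trost ligand, THF, rt). The cationic π-allyl complex of divalent palladium is attacked outside the metal sphere on the face remote from methyl and aryl, and the ligand antipode is chosen to reinforce this substrate bias. The route is rejoined at 12.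

**Further compounds**
F1 | step 11 | (1R,2S)-2-[(1R,5S)-5-hydroxy-2-oxo-1-(prop-2-en-1-yl)cyclohex-3-en-1-yl]-1-(3,4,5-trimethoxyphenyl)propyl acetate (C4 epimer of 19) | C=CC[C@]1([C@H](C)[C@@H](OC(C)=O)c2cc(OC)c(OC)c(OC)c2)C[C@H](O)C=CC1=O
F2 | step 11 | (1R,2S)-2-[(1R)-2,5-dioxo-1-(prop-2-en-1-yl)cyclohex-3-en-1-yl]-1-(3,4,5-trimethoxyphenyl)propyl acetate | C=CC[C@]1([C@H](C)[C@@H](OC(C)=O)c2cc(OC)c(OC)c(OC)c2)CC(=O)C=CC1=O
F3 | step 7 | (1R,2S,3R)-3-(2,2-dimethoxyethyl)-3-(hydroxymethyl)-2-methyl-1-(3,4,5-trimethoxyphenyl)hex-5-en-1-ol | C=CC[C@@](CC(OC)OC)([C@H](C)[C@@H](O)c1cc(OC)c(OC)c(OC)c1)CO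
F4 | step 7 | (1R,2S,3R)-3-[(tert-butyldimethylsilyloxy)methyl]-3-(2,2-dimethoxyethyl)-2-methyl-1-(3,4,5-trimethoxyphenyl)hex-5-en-1-ol | C=CC[C@@](CC(OC)OC)([C@H](C)[C@@H](O)c1cc(OC)c(OC)c(OC)c1)CO[Si](C)(C)C(C)(C)C
F5 | step 7 | (1R,2S,3R)-3-[(tert-butyldimethylsilyloxy)methyl]-3-(2,2-dimethoxyethyl)-2-methyl-1-(3,4,5-trimethoxyphenyl)hex-5-en-1-yl acetate | C=CC[C@@](CC(OC)OC)([C@H](C)[C@@H](OC(C)=O)c1cc(OC)c(OC)c(OC)c1)CO[Si](C)(C)C(C)(C)C
F6 | step 7 | (1R,2S,3R)-3-(2,2-dimethoxyethyl)-3-(hydroxymethyl)-2-methyl-1-(3,4,5-trimethoxyphenyl)hex-5-en-1-yl acetate | C=CC[C@@](CC(OC)OC)([C@H](C)[C@@H](OC(C)=O)c1cc(OC)c(OC)c(OC)c1)CO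
F7 | step 7 | (1R,2S,3R)-3-(2,2-dimethoxyethyl)-3-formyl-2-methyl-1-(3,4,5-trimethoxyphenyl)hex-5-en-1-yl acetate | C=CC[C@@](CC(OC)OC)([C@H](C)[C@@H](OC(C)=O)c1cc(OC)c(OC)c(OC)c1)C=O
F8 | step 7 | (1R,2S,3R)-3-(2,2-dimethoxyethyl)-3-[1-hydroxy-3-(trimethylsilyl)prop-2-yn-1-yl]-2-methyl-1-(3,4,5-trimethoxyphenyl)hex-5-en-1-yl acetate (either carbinol epimer) | C=CC[C@@](CC(OC)OC)([C@H](C)[C@@H](OC(C)=O)c1cc(OC)c(OC)c(OC)c1)C(O)C#C[Si](C)(C)C
F9 | step 6 | {[(4S,5R)-3-(2,2-dimethoxyethyl)-4-methyl-5-(3,4,5-trimethoxyphenyl)-4,5-dihydrofuran-2-yl]oxy}trimethylsilane | C[Si](C)(C)OC1=C(CC(OC)OC)[C@H](C)[C@@H](O1)c2cc(OC)c(OC)c(OC)c2
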